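The unbranched thirteen-carbon chain is cut between C8′ and C9′ (numbered from lactone C5). A nickel-hydride hydroalkylation joins the terminal C7′=C8′ olefin of an oct-7-enyl lactone imide to C9′ of 5-bromopentan-1-ol, anti-Markovnikov, in one operation and without a preformed organometallic. The step exploits the fact that this tether carries no branch or heteroatom between ring carbon C5 and the C13′ oxygen, so the trans C4/C5 stereocentres of the γ-lactone ring can be set beforehand by an Evans syn-aldol/lactonisation of a succinyl oxazolidinone with non-8-enal. Auxiliary cleavage, α-methylenation at C3 and O-acetylation complete the target.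

Key step: step 4

Remark: ring atoms are numbered O1, C2(=O), C3, C4(CO2H), C5; chain carbons C1′–C13′ run from C5 to the acetate oxygen. The target is the trans-(4S,5R) lactone, which is (2R,3S) in oxolane-3-carboxylic acid numbering. The C13′ oxygen is carried as the free alcohol and acetylated last, because an acetate would not survive the magnesium methyl carbonate of step 6.

Step 1
Reactants: 1 (S)-4-benzyl-1,3-oxazolidin-2-one; 2 methyl 4-chloro-4-oxobutanoate
Product: 3 methyl 4-[(4S)-4-benzyl-2-oxo-1,3-oxazolidin-3-yl]-4-oxobutanoate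
Conditions: Et3N, DMAP (cat.), CH2Cl2, 0 °C → rt
Reagents that add atoms: none
Why: DMAP-catalysed N-acylation of the oxazolidinone by the acid chloride, which leaves the methyl ester and the auxiliary stereocentre untouched.

Step 2
Reactants: 4 non-8-en-1-ol
Product: 5 non-8-enal
Conditions: TEMPO (cat.), PhI(OAc)2, CH2Cl2, rt
Reagents that add atoms: none
Why: TEMPO/oxoammonium oxidation of a primary alcohol stops at the aldehyde and does not touch the terminal olefin.

Step 3
Reactants: 3 methyl 4-[(4S)-4-benzyl-2-oxo-1,3-oxazolidin-3-yl]-4-oxobutanoate; 5 non-8-enal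
Product: 8 (4S)-4-benzyl-3-{[(2R,3S)-2-(oct-7-en-1-yl)-5-oxooxolan-3-yl]carbonyl}-1,3-oxazolidin-2-one, via boron Z-enolate 6 (not isolated), via syn-aldol hydroxy ester 7 (not isolated)
Conditions: Bu2BOTf, i-Pr2NEt, CH2Cl2, −78 → 0 °C; 5, −78 → 0 °C; pH 7 buffer, MeOH, 30% H2O2, 0 °C; TsOH (cat.), CH2Cl2, rt
Reagents that add atoms: none
Why: Evans syn-aldol reaction in which soft enolisation gives the imide (Z)-boron enolate 6 (the imide α-CH2 is far more acidic than the ester α-CH2), the aldehyde adds through a chair Zimmerman–Traxler transition state on the enolate face opposite the benzyl group to set C4 (S) and C5 (R), and the C5 oxygen of syn-adduct 7 then closes 5-exo-trig on the methyl ester to give the trans-γ-lactone.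

Step 4
Reactants: 8 (4S)-4-benzyl-3-{[(2R,3S)-2-(oct-7-en-1-yl)-5-oxooxolan-3-yl]carbonyl}-1,3-oxazolidin-2-one; 9 5-bromopentan-1-ol
Product: 10 (4S)-4-benzyl-3-{[(2R,3S)-2-(13-hydroxytridecyl)-5-oxooxolan-3-yl]carbonyl}-1,3-oxazolidin-2-one
Conditions: NiBr2·diglyme (10 mol %), 4,4′-di-tert-butyl-2,2′-bipyridine (12 mol %), (EtO)2MeSiH, Na2CO3, NaI (cat.), DMA, rt
Reagents that add atoms: none
Why: A ligated Ni–H, formed from the nickel salt, the silane and carbonate, adds across the terminal C7′=C8′ olefin of 8 with nickel on the terminal carbon; halogen-atom abstraction from 9 gives the 5-hydroxypentyl radical, which is captured at nickel, and C(sp3)–C(sp3) reductive elimination forms C8′–C9′. The closest known reaction type is the nickel-hydride-catalysed anti-Markovnikov reductive hydroalkylation of unactivated terminal alkenes with primary alkyl halides. No ring is closed and no stereocentre is created; C4 and C5, set in step 3, lie at least seven atoms from the reacting carbons and are not disturbed under these weakly basic, non-hydrolytic conditions. The step needs linear regioselectivity and chemoselectivity for the olefin over the imide, the lactone and the free hydroxyl. The monosubstituted, electronically unbiased olefin should deliver the primary alkylnickel (a chain-walked secondary alkylnickel reverts to it before coupling), and carbonyl groups and alcohols are inert to Ni–H/silane at room temperature.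

Step 5
Reactants: 10 (4S)-4-benzyl-3-{[(2R,3S)-2-(13-hydroxytridecyl)-5-oxooxolan-3-yl]carbonyl}-1,3-oxazolidin-2-one
Product: 12 (2R,3S)-2-(13-hydroxytridecyl)-5-oxooxolane-3-carboxylic acid, via peroxy acid 11 (not isolated)
Conditions: LiOH, 30% H2O2, THF/H2O 3:1, 0 °C; aq. Na2SO3; 1 M HCl
Reagents that add atoms: hydrogen peroxide, OO
Why: Hydroperoxide cleavage of the Evans imide attacks the exocyclic carbonyl selectively and, being weakly basic, should not epimerise C4 or open the lactone irreversibly, while sulfite reduces peracid 11 to the acid and the auxiliary is recovered.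

Step 6
Reactants: 12 (2R,3S)-2-(13-hydroxytridecyl)-5-oxooxolane-3-carboxylic acid
Product: 15 (2R,3S)-2-(13-hydroxytridecyl)-4-methylidene-5-oxooxolane-3-carboxylic acid, via malonic diacid 13 (not isolated), via Mannich adduct 14 (not isolated)
Conditions: MeOMgOCO2Me (2 M in DMF), 135 °C; 10% HCl, 0 °C; then 37% aq. HCHO, PhNHMe, NaOAc, AcOH, rt
Reagents that add atoms: formaldehyde, C=O
Why: Stiles carboxylation followed by decarboxylative Mannich methylenation, in which the magnesium-chelated C3 enolate next to the C4 carboxylate is trapped as malonic acid 13, which condenses with CH2O/PhNHMe to 14 and loses CO2 and N-methylaniline to give the exocyclic C3 methylene; C4 remains a non-enolisable carboxylate, so the trans C4/C5 relationship should be kept, and the C13′ alcohol returns on acidic work-up.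

Step 7
Reactants: 15 (2R,3S)-2-(13-hydroxytridecyl)-4-methylidene-5-oxooxolane-3-carboxylic acid
Product: 16 (2R,3S)-2-(13-acetoxytridecyl)-4-methylidene-5-oxooxolane-3-carboxylic acid (CNP0178400.1)
Conditions: AcCl, CH2Cl2, 0 °C → rt; then THF/H2O
Reagents that add atoms: acetyl chloride, CC(=O)Cl
Why: Base-free O-acetylation of the primary alcohol by an acyl chloride, in which any mixed anhydride at the C4 acid is hydrolysed on aqueous work-up and the absence of base avoids migration of the exocyclic double bond into the ring.

Compound list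
1 | (S)-4-benzyl-1,3-oxazolidin-2-one | O=C1OC[C@H](Cc2ccccc2)N1 | starting material
2 | methyl 4-chloro-4-oxobutanoate | COC(=O)CCC(=O)Cl | starting material
3 | methyl 4-[(4S)-4-benzyl-2-oxo-1,3-oxazolidin-3-yl]-4-oxobutanoate | COC(=O)CCC(=O)N1[C@@H](Cc2ccccc2)COC1=O | intermediate
4 | non-8-en-1-ol | C=CCCCCCCCO | starting material
5 | non-8-enal | C=CCCCCCCC=O | intermediate
6 | methyl (3Z)-4-[(4S)-4-benzyl-2-oxo-1,3-oxazolidin-3-yl]-4-[(dibutylboranyl)oxy]but-3-enoate | COC(=O)C/C=C(\OB(CCCC)CCCC)N1[C@@H](Cc2ccccc2)COC1=O | intermediate (not isolated)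
7 | methyl (3S,4R)-3-{[(4S)-4-benzyl-2-oxo-1,3-oxazolidin-3-yl]carbonyl}-4-hydroxydodec-11-enoate | O[C@H](CCCCCCC=C)[C@H](CC(=O)OC)C(=O)N1[C@@H](Cc2ccccc2)COC1=O | intermediate (not isolated)
8 | (4S)-4-benzyl-3-{[(2R,3S)-2-(oct-7-en-1-yl)-5-oxooxolan-3-yl]carbonyl}-1,3-oxazolidin-2-one | C1C(=O)O[C@H](CCCCCCC=C)[C@H]1C(=O)N2[C@@H](Cc3ccccc3)COC2=O | intermediate
9 | 5-bromopentan-1-ol | OCCCCCBr | starting material
10 | (4S)-4-benzyl-3-{[(2R,3S)-2-(13-hydroxytridecyl)-5-oxooxolan-3-yl]carbonyl}-1,3-oxazolidin-2-one | C1C(=O)O[C@H](CCCCCCCCCCCCCO)[C@H]1C(=O)N2[C@@H](Cc3ccccc3)COC2=O | intermediate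
11 | (2R,3S)-2-(13-hydroxytridecyl)-5-oxooxolane-3-carboperoxoic acid | C1C(=O)O[C@H](CCCCCCCCCCCCCO)[C@H]1C(=O)OO | intermediate (not isolated)
12 | (2R,3S)-2-(13-hydroxytridecyl)-5-oxooxolane-3-carboxylic acid | C1C(=O)O[C@H](CCCCCCCCCCCCCO)[C@H]1C(=O)O | intermediate
13 | (2R,3S)-2-(13-hydroxytridecyl)-5-oxooxolane-3,4-dicarboxylic acid (C4 epimers) | OC(=O)C1C(=O)O[C@H](CCCCCCCCCCCCCO)[C@H]1C(=O)O | intermediate (not isolated)
14 | (2R,3S)-2-(13-hydroxytridecyl)-4-{[methyl(phenyl)amino]methyl}-5-oxooxolane-3,4-dicarboxylic acid (C4 epimers) | CN(CC1(C(=O)O)C(=O)O[C@H](CCCCCCCCCCCCCO)[C@H]1C(=O)O)c2ccccc2 | intermediate (not isolated)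
15 | (2R,3S)-2-(13-hydroxytridecyl)-4-methylidene-5-oxooxolane-3-carboxylic acid | C=C1C(=O)O[C@H](CCCCCCCCCCCCCO)[C@H]1C(=O)O | intermediate
16 | (2R,3S)-2-(13-acetoxytridecyl)-4-methylidene-5-oxooxolane-3-carboxylic acid | C=C1C(=O)O[C@H](CCCCCCCCCCCCCOC(C)=O)[C@H]1C(=O)O | target

Total step count: 7. Longest linear sequence: 6 steps (1, 3, 4, 5, 6, 7); step 2 is a one-step branch.

Steps most likely to fail

Step 4. Nickel-hydride chain-walking or simple reduction of the olefin, hydrodebromination of the halide, or cyclisation of the bromo alcohol may compete with the coupling. The fallback sets out from 8: hydroboration with 9-BBN (THF, 0 °C → rt) should add boron to C8′ without touching imide or lactone and give the B-alkyl-9-borabicyclo[3.3.1]nonane F1. This is coupled with 9 in a B-alkyl Suzuki–Miyaura alkyl–alkyl reaction (Pd(OAc)2, PCy3, K3PO4·H2O, THF, rt), which forms the same C8′–C9′ bond and comes back to the route at 10.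

Step 6. α-Carboxylation of the hindered lactone may be slow, and the long heating may cause migration of the exocyclic double bond into the ring or epimerisation at C4. The fallback sets out from 12: excess NaHMDS (THF, −78 °C) forms the alkoxide/carboxylate/C3-enolate, and Eschenmoser's salt should give the α-(dimethylaminomethyl) lactone acid F2. Quaternisation with MeI (MeOH, rt) gives the trimethylammonium iodide F3, and NaHCO3 (EtOAc/H2O, rt) eliminates trimethylamine, coming back to the route at 15.

Step 7. Intermolecular esterification through a transient mixed anhydride at the C4 acid, hydrochlorination of the exocyclic alkene or its migration may accompany the acetylation. The fallback sets out from 15: a lipase-catalysed transesterification (immobilised Candida antarctica lipase B, vinyl acetate, MTBE, rt) acetylates only the primary alcohol under neutral conditions and arrives directly at 16; it makes no new compound (F0).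

Further compounds
F1 | step 4 | (4S)-4-benzyl-3-{[(2R,3S)-2-[8-(9-borabicyclo[3.3.1]nonan-9-yl)octyl]-5-oxooxolan-3-yl]carbonyl}-1,3-oxazolidin-2-one | C1C(=O)O[C@H](CCCCCCCCB2C3CCCC2CCC3)[C@H]1C(=O)N4[C@@H](Cc5ccccc5)COC4=O
F2 | step 6 | (2R,3S)-4-[(dimethylamino)methyl]-2-(13-hydroxytridecyl)-5-oxooxolane-3-carboxylic acid | CN(C)CC1C(=O)O[C@H](CCCCCCCCCCCCCO)[C@H]1C(=O)O
F3 | step 6 | {[(4S,5R)-4-carboxy-5-(13-hydroxytridecyl)-2-oxooxolan-3-yl]methyl}trimethylammonium iodide | C[N+](C)(C)CC1C(=O)O[C@H](CCCCCCCCCCCCCO)[C@H]1C(=O)O.[I-]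
F0 | step 7 | none | none
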